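## The problem

Target 14 is a benzophenone. A ketone carbon links C1' of ring A (2-hydroxy-4,6-dimethoxyphenyl) to C5 of a 2,2-dimethyl-2H-chromene, whose benzo ring B carries a free hydroxyl at C7 and whose pyran ring C (O1, C2, C3, C4) is fused across C4a–C8a. There is no stereocentre, so the difficulty lies in regiochemistry and chemoselectivity. On ring B, C4a must lie between the acyl-bearing C5 and the oxygen-bearing C8a, and not between the two ring oxygens; direct annulation of a free resorcinol leaves exactly this choice open. The ketone is surrounded by three ortho substituents (the C2' oxygen, the C6' methoxy group and C4a), so the bond that creates it must tolerate crowding. The chromene is an electron-rich styrenyl ether with an allylic tertiary C2–O1 bond and will not survive strong Lewis or protic acid, hydrogenation or electrophilic oxidants. Ring A keeps two methyl ethers while the C2' and C7 oxygens end free, which excludes a late demethylation and requires these two oxygens to carry groups that come off gently. The enabling feature is that ring C hangs on the phenol oxygen at C8a and on C4 at C4a, with C4a next to the carbonyl-bearing C5: this is a salicylaldehyde whose formyl carbon (future C4) sits between a hydroxyl (future O1) and an ester (future ketone carbon).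

## Retrosynthesis

Target 14 is first related to its bis(methoxymethyl) ether 13. No skeletal bond is cut; the two phenols that must end free (C2' and C7) are masked. An acetal is preferred at C7 to a silyl ether because it is indifferent to a warm secondary amine and to an aryllithium. It is preferred to a benzyl or methyl ether because its removal needs neither hydrogen nor a boron halide, which would attack the chromene or the ring A methyl ethers. The same group on both oxygens allows one closing operation, which must use acid mild enough to spare the C3=C4 double bond.

The bond between the carbonyl carbon and C1' of 13 is cut next, giving chromene ester 9 and aryllithium 12. Compound 12 goes back to arene 11 by removal of lithium, and 11 to phenol 10 by removal of the acetal. Cutting at C5 instead would need a C5-metalated chromene and an acyl donor on the crowded ring A, and a Friedel–Crafts union would expose the chromene to Lewis acid. The chosen cut lets the ketone carbon be the ester carbon that ring B carries from the start. The two halves are of similar size. The forward reaction must metalate 11 between the acetal oxygen and a methoxy group, not between the two methoxy groups, and must stop after one addition to the ester.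

Chromene 9 is then opened at C3–C4 and O1–C2, which removes ring C and returns salicylaldehyde 5 and boronic acid 6. The neighbouring chromene constructions (condensing a free resorcinol ester with an unsaturated aldehyde, or rearranging an aryl propargyl ether) must choose between two open ortho positions and tend to favour the carbon between the two oxygens, which is the wrong one. In 5 the choice is already made: the formyl carbon is C4 and the only free hydroxyl beside it is O1. Precursor 5 is a monocyclic, tetrasubstituted benzene and 6 is commercial. The forward reaction has to deliver the alkenyl group to the formyl carbon in the presence of the ester and then close the pyran, passing through 7 and 8.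

Salicylaldehyde 5 is simplified by removing its protecting groups and its formyl carbon. The acetal on the C5 oxygen leads back to dihydroxy aldehyde 4, the two hydroxyls of 4 to the benzyl ethers of 3, and the bond between C2 and the formyl carbon of 3 is cut to give benzoate 1. Formylation is placed on the bis-ether because there the site para to one oxygen and ortho to the ester is reliably preferred over the site between the two oxygens. Benzyl is chosen over methyl because it leaves at −78 °C, whereas a demethylation strong enough for a methoxy group para to a formyl group would endanger the adjacent ester. Compound 1 is a symmetrical commercial benzoate. The forward steps need one regioselective electrophilic substitution and one site-selective alkylation, the latter decided by the hydrogen bond from the C3 hydroxyl to the formyl oxygen.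

## Roads not taken

Alternative 1: This plan cuts C5–C(=O) and C4a–C4 together.
- Key step: 1-iodo-2,4-bis(methoxymethoxy)benzene A1 would enter a Catellani reaction. Its free ortho carbon would be acylated by 2,4-dimethoxy-6-(methoxymethoxy)benzoic anhydride A2, and its ipso carbon would end in a Heck reaction with 2-methylbut-3-en-2-ol A3. The product would be [2-[(E)-3-hydroxy-3-methylbut-1-enyl]-3,5-bis(methoxymethoxy)phenyl][2,4-dimethoxy-6-(methoxymethoxy)phenyl]methanone A4. Acid would then remove the three acetals and close ring C by cyclodehydration, giving 14.
- Merits: It is the most convergent plan. The ketone and C4 are installed in one operation, ring B needs no formylation or protecting-group exchange, and the ortho oxygen of A1 is the kind of blocking group the relay requires.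
- Weak points: The acyl donor A2 is doubly ortho-substituted and electron-rich. It must add to the aryl–norbornyl palladacycle (a tetravalent palladium stage) and then give a ketone with three ortho substituents, whereas ortho-acylation of this type is established for unhindered acyl donors. Half of A2 is discarded, and A2 itself costs a carboxylation and a dehydration beyond 11. The E-alkene of A4 cannot close directly and must ionise under the same acid that threatens the finished chromene.
- Comparison: If the key step worked, this road would be shorter than the chosen one by two or three steps on the longest line, and in step economy it is better. The chosen plan sets against this that every bond-forming step belongs to a reaction class whose scope already covers the substrate type, and that the regiochemistry of ring B is fixed by an ordinary electrophilic substitution.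

Alternative 2: This plan cuts both bonds to the ketone carbon.
- Key step: A carbonylative Stille coupling with zerovalent palladium would join 2,2-dimethyl-7-[(triisopropylsilyl)oxy]-2H-chromen-5-yl trifluoromethanesulfonate A5 and tributyl[2,4-dimethoxy-6-(methoxymethoxy)phenyl]stannane A6. The product would be [2,4-dimethoxy-6-(methoxymethoxy)phenyl][2,2-dimethyl-7-(triisopropylsilyloxy)-2H-chromen-5-yl]methanone A7, two deprotections from 14.
- Merits: Triflate A5 would come from 2,2-dimethyl-2H-chromene-5,7-diol A8, available by annulating a symmetrical benzenetriol where no regiochemical question arises. The carbonyl carbon comes from the gas phase, and no organolithium meets an ester.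
- Weak points: The C5 and C7 hydroxyls of A8 differ only in the peri contact of C5–OH with C4–H, so silylation at C7 followed by triflation at C5 rests on a modest steric bias. The stannane A6 has two ortho substituents and transmetalates slowly to an acyl–palladium species. The electron-rich triflate adds slowly to palladium in a carbonylative atmosphere. Direct coupling, reduction of the acyl intermediate and protodestannylation then compete, and stoichiometric tin has to be handled.
- Comparison: The step count is about the same as in the chosen plan, and the one-step access to the chromene nucleus is better than the four steps needed to reach 9. The chosen plan sets against this an unambiguous C5/C7 assignment (the carbon substituent is on the ring from compound 1 onward) and a hindered ketone bond made by polar addition, which tolerates ortho substituents better than transmetalation does.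

Alternative 3: This plan cuts C8a–O1, C4a–C4 and O1–C2.
- Key step: Fluoride would release 3-bromo-5-(methoxymethoxy)benzyne A10 from 2-bromo-4-(methoxymethoxy)-6-(trimethylsilyl)phenyl trifluoromethanesulfonate A9. The carbonyl group of 3-methylbut-2-enal A11 would add across the aryne, and the benzoxete would open to a vinyl ortho-quinone methide that closes to 5-bromo-7-(methoxymethoxy)-2,2-dimethyl-2H-chromene A12.
- Merits: The last event is the same oxa-6π closure as in the chosen plan. Regiochemistry comes from the bromine, which polarises the aryne so that the carbonyl oxygen bonds to the remote aryne carbon. The bromide of A12 is a forgiving handle: after bromine–lithium exchange it could be joined to a ring A aldehyde of fixed substitution, with no question of over-addition or of metalation regiochemistry.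
- Weak points: Precursor A9 carries four different substituents and needs protection, ortho-silylation and triflation of a bromoresorcinol derivative. Insertion of arynes into enal carbonyl groups is usually only moderately efficient and is run with an excess of one partner. After A12, the ketone still requires an addition, an oxidation and a deprotection.
- Comparison: In the handle it delivers, this road is better than the chosen one. The chosen plan sets against this a four-step access to 9 from a commercial benzoate with the ketone carbon already in place, whereas A9 alone is likely to cost as many steps as the whole sequence to 9.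

Key step: step 4

Assumption: the target has no stereocentre, so the stereogenic intermediates (7 and, in a fallback, F6) are racemic; compounds 1, 6 and 10 are taken as commercial.

Step 1
Reactants: 1 methyl 3,5-bis(benzyloxy)benzoate
Product: 3 methyl 3,5-bis(benzyloxy)-2-formylbenzoate, via aryl iminium chloride 2 (not isolated)
Conditions: POCl3, DMF, 0 → 90 °C; then ice-water
Reagents that add atoms: N,N-dimethylformamide, CN(C)C=O (formyl carbon); water, O (formyl oxygen)
Why: Vilsmeier–Haack formylation; the chloroiminium ion should attack C2, which is para to one ether oxygen and ortho to the other, rather than the more crowded site between the two benzyloxy groups, as is established for 3,5-dialkoxybenzoates. Iminium salt 2 is hydrolysed on work-up, and the ester and benzyl ethers are inert to POCl3 and DMF.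

Step 2
Reactants: 3 methyl 3,5-bis(benzyloxy)-2-formylbenzoate
Product: 4 methyl 2-formyl-3,5-dihydroxybenzoate
Conditions: BCl3, C6HMe5, CH2Cl2, −78 °C; then H2O
Reagents that add atoms: none
Why: Lewis-acid debenzylation with BCl3 and pentamethylbenzene as a non-basic benzyl-cation trap cleaves aryl benzyl ethers at −78 °C, where the methyl ester and the aldehyde are not touched and the freed resorcinol is not C-benzylated.

Step 3
Reactants: 4 methyl 2-formyl-3,5-dihydroxybenzoate
Product: 5 methyl 2-formyl-3-hydroxy-5-(methoxymethoxy)benzoate
Conditions: MOMCl (1.05 equiv), DIPEA, CH2Cl2, 0 °C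
Reagents that add atoms: chloromethyl methyl ether, COCCl
Why: Site-selective O-alkylation; the C3 hydroxyl is held in a hydrogen bond to the formyl oxygen, so one equivalent of the chloride should alkylate the more acidic, unencumbered C5 hydroxyl para to the aldehyde, as is routine for 2,4-dihydroxybenzaldehydes.

Step 4
Reactants: 5 methyl 2-formyl-3-hydroxy-5-(methoxymethoxy)benzoate; 6 (2-methylprop-1-en-1-yl)boronic acid
Product: 9 methyl 7-(methoxymethoxy)-2,2-dimethyl-2H-chromene-5-carboxylate, via allylic amine 7 (not isolated), via vinyl ortho-quinone methide 8 (not isolated)
Conditions: 6 (1.5 equiv), Bn2NH (0.4 equiv), 1,4-dioxane, 90 °C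
Reagents that add atoms: none
Why: This is a Petasis borono-Mannich condensation followed by amine loss and electrocyclisation, the established amine-promoted route from salicylaldehydes and alkenylboronic acids to 2H-chromenes; the β,β-dimethyl partner is a less common member of that class. Dibenzylamine condenses with the formyl group of 5 to an iminium phenoxide, the phenoxide oxygen binds 6 as a tetracoordinate boronate, and the boron-bearing alkenyl carbon migrates intramolecularly to the iminium carbon, forming C3–C4 and racemic allylic amine 7. At 90 °C the phenol expels dibenzylamine, assisted by the para acetal oxygen, which gives vinyl ortho-quinone methide 8 and returns the amine to the cycle. Ring C closes by a thermal disrotatory oxa-6π electrocyclisation across the O=C8a–C4a=C4–C3=C2 array of 8, forming O1–C2 at the dimethyl-substituted terminus; re-aromatisation of ring B makes the closure irreversible. No stereocentre results because C2 carries two methyl groups, and the stereocentre of 7 is erased on the way. The step needs chemoselectivity for the aldehyde over the ester and a single site of closure: only the formyl carbon forms an iminium, only a boronate held on the adjacent phenoxide can deliver the alkenyl group, and the second ring oxygen is capped as its acetal. The ring position of C4 and O1 was therefore fixed by the formylation of step 1, and the ester, acetal and aryl ether groups are inert to a secondary amine and a boronic acid in dioxane.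

Step 5
Reactants: 10 3,5-dimethoxyphenol
Product: 11 1,3-dimethoxy-5-(methoxymethoxy)benzene
Conditions: NaH, MOMCl, THF, 0 °C → rt
Reagents that add atoms: chloromethyl methyl ether, COCCl
Why: Williamson-type O-alkylation of the sodium phenoxide; the acetal serves both as the protecting group and as the director of the metalation that follows.

Step 6
Reactants: 11 1,3-dimethoxy-5-(methoxymethoxy)benzene; 9 methyl 7-(methoxymethoxy)-2,2-dimethyl-2H-chromene-5-carboxylate
Product: 13 [2,4-dimethoxy-6-(methoxymethoxy)phenyl][7-(methoxymethoxy)-2,2-dimethyl-2H-chromen-5-yl]methanone, via aryllithium 12 (not isolated)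
Conditions: 11 (1.3 equiv), n-BuLi (1.2 equiv), THF, 0 °C; then 9, −78 → 0 °C; then H2O
Reagents that add atoms: none
Why: Directed ortho-metalation followed by acyl substitution; the chelating acetal oxygen should guide n-BuLi to one of the two equivalent positions between it and a methoxy group, and the resulting 12 adds to the ester carbonyl of 9. Addition should stop at the ketone because 13 has three ortho substituents around the carbonyl and the nucleophile is itself doubly ortho-substituted; the acetals, aryl ethers and chromene are inert to the aryllithium at low temperature.

Step 7
Reactants: 13 [2,4-dimethoxy-6-(methoxymethoxy)phenyl][7-(methoxymethoxy)-2,2-dimethyl-2H-chromen-5-yl]methanone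
Product: 14 (2-hydroxy-4,6-dimethoxyphenyl)(7-hydroxy-2,2-dimethyl-2H-chromen-5-yl)methanone
Conditions: aq. HCl (3 M), MeOH, 45 °C
Reagents that add atoms: none
Why: Acid-catalysed acetal exchange in methanol frees both phenols, the ring A acetal being activated by the adjacent ketone. Aryl methyl ethers are stable to these conditions, and 2,2-dimethyl-2H-chromenes are known to tolerate dilute methanolic HCl at moderate temperature.

Compound list

1 | methyl 3,5-bis(benzyloxy)benzoate | COC(=O)c1cc(OCc2ccccc2)cc(OCc2ccccc2)c1 | starting material
2 | N-{[2,4-bis(benzyloxy)-6-(methoxycarbonyl)phenyl]methylidene}-N-methylmethanaminium chloride | COC(=O)c1cc(OCc2ccccc2)cc(OCc2ccccc2)c1C=[N+](C)C.[Cl-] | intermediate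
3 | methyl 3,5-bis(benzyloxy)-2-formylbenzoate | COC(=O)c1cc(OCc2ccccc2)cc(OCc2ccccc2)c1C=O | intermediate
4 | methyl 2-formyl-3,5-dihydroxybenzoate | COC(=O)c1cc(O)cc(O)c1C=O | intermediate
5 | methyl 2-formyl-3-hydroxy-5-(methoxymethoxy)benzoate | COC(=O)c1cc(OCOC)cc(O)c1C=O | intermediate
6 | (2-methylprop-1-en-1-yl)boronic acid | CC(C)=CB(O)O | starting material
7 | methyl 2-[1-(dibenzylamino)-3-methylbut-2-en-1-yl]-3-hydroxy-5-(methoxymethoxy)benzoate (racemic) | COC(=O)c1cc(OCOC)cc(O)c1C(C=C(C)C)N(Cc1ccccc1)Cc1ccccc1 | intermediate
8 | methyl 3-(methoxymethoxy)-6-(3-methylbut-2-en-1-ylidene)-5-oxocyclohexa-1,3-diene-1-carboxylate | COC(=O)C1=CC(OCOC)=CC(=O)C1=CC=C(C)C | intermediate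
9 | methyl 7-(methoxymethoxy)-2,2-dimethyl-2H-chromene-5-carboxylate | COC(=O)c1cc(OCOC)cc2OC(C)(C)C=Cc12 | intermediate
10 | 3,5-dimethoxyphenol | COc1cc(O)cc(OC)c1 | starting material
11 | 1,3-dimethoxy-5-(methoxymethoxy)benzene | COCOc1cc(OC)cc(OC)c1 | intermediate
12 | [2,4-dimethoxy-6-(methoxymethoxy)phenyl]lithium | [Li]c1c(OC)cc(OC)cc1OCOC | intermediate
13 | [2,4-dimethoxy-6-(methoxymethoxy)phenyl][7-(methoxymethoxy)-2,2-dimethyl-2H-chromen-5-yl]methanone | COCOc1cc(OC)cc(OC)c1C(=O)c1cc(OCOC)cc2OC(C)(C)C=Cc12 | intermediate
14 | (2-hydroxy-4,6-dimethoxyphenyl)(7-hydroxy-2,2-dimethyl-2H-chromen-5-yl)methanone | COc1cc(O)c(C(=O)c2cc(O)cc3c2C=CC(C)(C)O3)c(OC)c1 | target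

Total step count: 7. Longest linear sequence: 6 steps (steps 1, 2, 3, 4, 6 and 7); step 5 prepares the ring A partner.

Least certain steps

Step 4 (key step). The most likely failure is slow boron-to-carbon transfer at a formyl group flanked on both sides. Protodeboronation of 6 at 90 °C and attack of the carbinolamine oxygen on the neighbouring ester (lactonisation with loss of methanol) would then gain ground. The fallback sets out from 5 and returns at 9, and builds the same two bonds stepwise by known reactions.
- Wittig olefination of 5 with the stabilised ylide Ph3P=CHC(O)CH3 (toluene, 90 °C) should give methyl 3-hydroxy-5-(methoxymethoxy)-2-[(1E)-3-oxobut-1-en-1-yl]benzoate F1. No oxygen nucleophile is ever placed on the benzylic carbon.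
- The methylcerium reagent from MeLi and CeCl3 (THF, −78 °C) adds to ketones in preference to esters and in the 1,2-sense to enones. It should give methyl 3-hydroxy-2-[(1E)-3-hydroxy-3-methylbut-1-en-1-yl]-5-(methoxymethoxy)benzoate F2.
- PPTS in toluene at 80 °C should ionise the tertiary allylic alcohol of F2 to the protonated form of 8, which closes to 9.

Step 6. The most likely failure is incomplete or over-extended acyl transfer. The tetrahedral adduct of two ortho-crowded partners may form slowly at −78 °C, and once it collapses on warming the ketone competes with unreacted ester for the remaining aryllithium. A lesser concern is metalation of 11 between its two methoxy groups. The fallback sets out from 9 and returns at 13.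
- Reduction of 9 with diisobutylaluminium hydride (CH2Cl2, −78 °C) should give [7-(methoxymethoxy)-2,2-dimethyl-2H-chromen-5-yl]methanol F4.
- MnO2 (CH2Cl2, rt) should oxidise F4 to 7-(methoxymethoxy)-2,2-dimethyl-2H-chromene-5-carbaldehyde F5.
- Addition of 12 to F5, where a second addition is impossible, should give racemic [2,4-dimethoxy-6-(methoxymethoxy)phenyl][7-(methoxymethoxy)-2,2-dimethyl-2H-chromen-5-yl]methanol F6.
- Dess–Martin periodinane (NaHCO3, CH2Cl2) should oxidise F6 to 13.

Step 7. The most likely failure is acid-promoted addition of methanol or chloride across the electron-rich C3=C4 bond, or ionisation of the allylic C2–O1 bond, before the less activated C7 acetal has been cleaved. The fallback sets out from 4 and returns at 14, and uses an orthogonal protecting scheme in which C7 carries a fluoride-labile group.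
- TBSCl and imidazole (CH2Cl2, 0 °C) should silylate the non-chelated hydroxyl of 4 to give methyl 5-[(tert-butyldimethylsilyl)oxy]-2-formyl-3-hydroxybenzoate F7.
- The conditions of step 4 with 6 should convert F7 into methyl 7-[(tert-butyldimethylsilyl)oxy]-2,2-dimethyl-2H-chromene-5-carboxylate F8.
- Addition of 12 as in step 6 should give {7-[(tert-butyldimethylsilyl)oxy]-2,2-dimethyl-2H-chromen-5-yl}[2,4-dimethoxy-6-(methoxymethoxy)phenyl]methanone F9.
- Bu4NF (THF, 0 °C) should give (7-hydroxy-2,2-dimethyl-2H-chromen-5-yl)[2,4-dimethoxy-6-(methoxymethoxy)phenyl]methanone F10.
- Only the ketone-activated ring A acetal then remains, and PPTS in MeOH at 40 °C should remove it to give 14.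

Further compounds

F1 | step 4 | methyl 3-hydroxy-5-(methoxymethoxy)-2-[(1E)-3-oxobut-1-en-1-yl]benzoate | COC(=O)c1cc(OCOC)cc(O)c1/C=C/C(C)=O
F2 | step 4 | methyl 3-hydroxy-2-[(1E)-3-hydroxy-3-methylbut-1-en-1-yl]-5-(methoxymethoxy)benzoate | COC(=O)c1cc(OCOC)cc(O)c1/C=C/C(C)(C)O
F4 | step 6 | [7-(methoxymethoxy)-2,2-dimethyl-2H-chromen-5-yl]methanol | COCOc1cc(CO)c2C=CC(C)(C)Oc2c1
F5 | step 6 | 7-(methoxymethoxy)-2,2-dimethyl-2H-chromene-5-carbaldehyde | COCOc1cc(C=O)c2C=CC(C)(C)Oc2c1
F6 | step 6 | [2,4-dimethoxy-6-(methoxymethoxy)phenyl][7-(methoxymethoxy)-2,2-dimethyl-2H-chromen-5-yl]methanol (racemic) | COCOc1cc(OC)cc(OC)c1C(O)c1cc(OCOC)cc2OC(C)(C)C=Cc12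
F7 | step 7 | methyl 5-[(tert-butyldimethylsilyl)oxy]-2-formyl-3-hydroxybenzoate | COC(=O)c1cc(O[Si](C)(C)C(C)(C)C)cc(O)c1C=O
F8 | step 7 | methyl 7-[(tert-butyldimethylsilyl)oxy]-2,2-dimethyl-2H-chromene-5-carboxylate | COC(=O)c1cc(O[Si](C)(C)C(C)(C)C)cc2OC(C)(C)C=Cc12
F9 | step 7 | {7-[(tert-butyldimethylsilyl)oxy]-2,2-dimethyl-2H-chromen-5-yl}[2,4-dimethoxy-6-(methoxymethoxy)phenyl]methanone | COCOc1cc(OC)cc(OC)c1C(=O)c1cc(O[Si](C)(C)C(C)(C)C)cc2OC(C)(C)C=Cc12
F10 | step 7 | (7-hydroxy-2,2-dimethyl-2H-chromen-5-yl)[2,4-dimethoxy-6-(methoxymethoxy)phenyl]methanone | COCOc1cc(OC)cc(OC)c1C(=O)c1cc(O)cc2OC(C)(C)C=Cc12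
A1 | alternative 1 | 1-iodo-2,4-bis(methoxymethoxy)benzene | COCOc1ccc(I)c(OCOC)c1
A2 | alternative 1 | 2,4-dimethoxy-6-(methoxymethoxy)benzoic anhydride | COCOc1cc(OC)cc(OC)c1C(=O)OC(=O)c1c(OC)cc(OC)cc1OCOC
A3 | alternative 1 | 2-methylbut-3-en-2-ol | CC(C)(O)C=C
A4 | alternative 1 | [2-[(E)-3-hydroxy-3-methylbut-1-enyl]-3,5-bis(methoxymethoxy)phenyl][2,4-dimethoxy-6-(methoxymethoxy)phenyl]methanone | COCOc1cc(OC)cc(OC)c1C(=O)c1cc(OCOC)cc(OCOC)c1/C=C/C(C)(C)O
A5 | alternative 2 | 2,2-dimethyl-7-[(triisopropylsilyl)oxy]-2H-chromen-5-yl trifluoromethanesulfonate | CC1(C)C=Cc2c(OS(=O)(=O)C(F)(F)F)cc(O[Si](C(C)C)(C(C)C)C(C)C)cc2O1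
A6 | alternative 2 | tributyl[2,4-dimethoxy-6-(methoxymethoxy)phenyl]stannane | CCCC[Sn](CCCC)(CCCC)c1c(OC)cc(OC)cc1OCOC
A7 | alternative 2 | [2,4-dimethoxy-6-(methoxymethoxy)phenyl][2,2-dimethyl-7-(triisopropylsilyloxy)-2H-chromen-5-yl]methanone | COCOc1cc(OC)cc(OC)c1C(=O)c1cc(O[Si](C(C)C)(C(C)C)C(C)C)cc2OC(C)(C)C=Cc12
A8 | alternative 2 | 2,2-dimethyl-2H-chromene-5,7-diol | CC1(C)C=Cc2c(O)cc(O)cc2O1
A9 | alternative 3 | 2-bromo-4-(methoxymethoxy)-6-(trimethylsilyl)phenyl trifluoromethanesulfonate | COCOc1cc(Br)c(OS(=O)(=O)C(F)(F)F)c([Si](C)(C)C)c1
A10 | alternative 3 | 3-bromo-5-(methoxymethoxy)benzyne | BrC1=CC(OCOC)=CC#C1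
A11 | alternative 3 | 3-methylbut-2-enal | CC(C)=CC=O
A12 | alternative 3 | 5-bromo-7-(methoxymethoxy)-2,2-dimethyl-2H-chromene | COCOc1cc(Br)c2C=CC(C)(C)Oc2c1
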